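The runs are simulated for an exercise; the scatter is artificial.

The constants of this flask are hidden, so the two earlier runs have to stand in for them.

all flasks: substrate 0.050 M
- east: coupling partner 1.8 equiv; second reagent 0.053 equiv (fed, over 2.0 min); third reagent 1.3 equiv; run made earlier; the fed solution adds 1.0 times the starting volume
- north-west: coupling partner 1.8 equiv; second reagent 5.2 equiv (fed, over 2.0 min); third reagent 1.3 equiv; run made earlier; the fed solution adds 1.0 times the starting volume
- elm: coupling partner 1.80 equiv; second reagent 0.0800 equiv (fed, over 2.0 min); third reagent 1.30 equiv; the fed solution adds 1.0 times the starting volume; time 5.0 min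
- larch: coupling partner 1.80 equiv; second reagent 0.250 equiv (fed, over 2.0 min); third reagent 1.30 equiv; the fed solution adds 1.0 times the starting volume; time 5.0 min
- oak: coupling partner 1.80 equiv; second reagent 0.800 equiv (fed, over 2.0 min); third reagent 1.30 equiv; the fed solution adds 1.0 times the starting volume; time 5.0 min
- birch: coupling partner 1.80 equiv; second reagent 2.00 equiv (fed, over 2.0 min); third reagent 1.30 equiv; the fed solution adds 1.0 times the starting volume; time 5.0 min
- ash: coupling partner 1.80 equiv; second reagent 6.00 equiv (fed, over 2.0 min); third reagent 1.30 equiv; the fed solution adds 1.0 times the starting volume; time 5.0 min

- east (time / min: intermediate A / %, target / %): 0.333: 2.4, 0; 1.00: 5.2, 0; 2.00: 6.1, 0; 2.50: 7.5, 0; 4.00: 8.3, 0.1; 5.00: 9.5, 0.1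
- north-west (time / min: intermediate A / %, target / %): 0.833: 4.6, 0; 1.50: 4.9, 0.2; 2.50: 5.9, 0.3; 3.00: 6.2, 0; 4.00: 5.3, 0.1; 5.00: 5.9, 0.5

(standard deviation of a reading: 0.3 percentage points)

- percentages count the substrate that a species holds: one homo dimer counts as two
- every charge counts on the volume at the start, and the solution that is fed holds the whole dose
- steps that have been proposed: second reagent + intermediate A -> intermediate B; coupling partner <-> dormant form; third reagent + intermediate B -> target; 2 substrate -> homo dimer; substrate + coupling partner -> intermediate A
- "hardly changes" means that all values lie within two and a half points (for a concentration: within two and a half percent of the largest)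

* amount of intermediate A at the end, in percent of the substrate charged for elm, larch, oak, birch, ash, in this order
* how that number moves from the first to the last of them (falls all the way / falls, then rises / rises all the way / hardly changes / rises, then falls)

Take the main step first: substrate and coupling partner form intermediate A. East, with 0.053 equiv of second reagent, shows this formation curve, reaching 6.1% at 2.00 min and 9.5% at 5.00 min.

Add the side processes next. East gains 3.4 percentage points over the last 3.00 min, so formation slows as the feed dilutes the flask; homo dimer and dormant form may share in this. Neither of those steps contains the second reagent, and the runs and the new flasks have the same charges of substrate, coupling partner and third reagent and the same feed volume. The formation curve can therefore be carried across the doses.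

Add the drain last. Intermediate A goes to intermediate B at a rate proportional to c(second reagent) times c(intermediate A), and north-west, at 5.2 equiv, ends at 5.9%. Intermediate A reads at most 9.5% of the substrate charged, against doses of 0.800 equiv and above in oak, birch and ash. In these flasks the dose should stay near its charge, which makes the drain a pseudo-first-order loss of intermediate A. The third reagent acts on intermediate B, downstream of the asked number.

My own reckoning takes the end amount of intermediate A to fall by the same factor for each added equivalent. Call 7.49 equiv the halving dose: the dose of second reagent that cuts the amount of intermediate A at 5.00 min to half, read from the end readings of east and north-west. Each of those readings carries a scatter of 0.3 points. From east's value, this gives 9.48%, 9.33%, 8.87%, 7.93% and 5.48%.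

The forecast, “assuming first order in the second reagent”, gives 9.4%, 9.3%, 8.8%, 7.9% and 5.5%, with the shape: falls all the way. The two reckonings differ slightly: for elm mine gives 9.48% against the forecast's 9.4%, and for ash 5.48% against the forecast's 5.5%.

The flask gives 9.21%, 9.04%, 8.54%, 7.55% and 5.07%: falls all the way.

    second reagent + intermediate A → intermediate B (k = 0.0212 M⁻¹ s⁻¹)
    coupling partner ⇌ dormant form (K = 0.193, k = 0.00276 s⁻¹)
    third reagent + intermediate B → target (k = 0.0330 M⁻¹ s⁻¹)
    2 substrate → homo dimer (k = 0.267 M⁻¹ s⁻¹)
    substrate + coupling partner → intermediate A (k = 0.0193 M⁻¹ s⁻¹)

In ash, 99.3% of the second reagent's charge still stands at 5.00 min. Started from elm's 9.21%, the halving dose of 7.49 equiv gives 7.71% for birch, which stands at 7.55%, and 5.32% for ash, which stands at 5.07%.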